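## Analysis of the target

Compound 10 is an unsymmetrical bis-coumarin: two 2H-chromen-2-one bicycles joined by one ether oxygen that runs from C3 of the unprimed unit (6-OMe, 7-OH) to C7' of the primed unit, which is the skeleton of scopoletin 5 (6'-OMe). The molecule is flat and has no stereocentre, so nothing has to be controlled in space; the problems are connectivity and chemoselectivity. Sensitive functions are the two lactones (opened by hydroxide or alkoxide), the free C7 phenol on an electron-rich ring (easily oxidised or alkylated), the C3'=C4' enoate of the primed unit (reducible and photoactive) and the oxygenated arene positions open to electrophiles. The hard bond is C3–O: C3 is an sp2 carbon of an electron-poor pyranone next to the lactone carbonyl, and its partner oxygen belongs to a weakly nucleophilic, base-sensitive 7-hydroxycoumarin, so an aryl-type C–O coupling at C3 is an unattractive way to join the halves. A second difficulty is that the two halves are almost the same heterocycle and must be made different at the right moment. The strategy rests on the place of O1 in the unprimed unit: it lies between aromatic C8a and carbonyl C2, which is where an oxygen atom is left when a 1-indanone is ring-expanded by a Baeyer–Villiger reaction with migration of the aryl carbon. With O1 taken out, C2, C3, C4, C4a and C8a form the five-membered ring of an indan-1-one, C3 becomes the sp3 carbon alpha to a ketone, and the ether can be closed there by SN2 displacement with 5.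

## Retrosynthetic reasoning

The first cut is the benzyl–oxygen bond of 9, which sets the C7 phenol of 10 free last. The phenol has to stay masked up to this point, because free it would compete with 5 as a nucleophile and would not survive a peroxy acid or a quinone oxidant. A benzyl ether withstands all of that and can be removed by a boron trihalide at low temperature, which leaves the two methyl ethers, the lactones and the C3'=C4' bond alone; a hydrogenolysis, which would endanger that double bond, is not needed.

Next the C3=C4 double bond of 9 is taken back to a single bond, giving the chroman-2-one 8. This is the condition for the key step, which delivers a saturated lactone. Forward, a high-potential quinone has to remove hydride from benzylic C4 (para to the C7 oxygen) and a proton from C3. The step also erases the one stereocentre of the route, so 8 and everything before it may be racemic.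

The key disconnection removes O1: the bonds O1–C8a and O1–C2 are cut and C8a is joined to C2, which contracts the lactone to the indan-1-one 6. C2, C3, C4, C4a, C8a, C6 and C7 of the chromanone are C1, C2, C3, C3a, C7a, C5 and C6 of the indanone. The cut is made here because it turns C3 from a lactone alpha carbon (later a vinylic carbon) into the alpha carbon of a ketone, where a C–O bond is easy to make. Forward, a peroxy acid must add to the ketone to give the adduct 7, and in 7 the aryl carbon must migrate in preference to the oxygen-bearing C2; the methoxy group para to the migrating carbon is what makes this reasonable.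

The ether of 6 is cut on its sp3 side, between C2 of the indanone and oxygen, to the alpha-bromo ketone 4 and the phenol 5. The other C–O bond of the ether, to C7' of an electron-rich arene, would call for a metal-mediated aryl coupling. The chosen cut needs only an SN2 reaction, brings in the whole primed half in one piece and in its final oxidation state, and makes the two halves different from the outset. Forward, the phenoxide of 5 must substitute faster than it eliminates.

Removing bromine from 4 gives the ketone 3. C2 is the only enolisable position, so regiochemistry is not in question; the forward reaction has to brominate there once and leave the electron-rich ring alone.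

Cutting the benzyl ether of 3 gives the phenol 1 and the halide 2. Compound 1 already carries methoxy and hydroxy groups in the 5,6-pattern that the ring expansion turns into the 6,7-pattern of 10, so no arene functionalisation is needed anywhere in the route.

## Alternatives that were turned down

Alternative 1: Both bonds to C3 are cut at once, the ether bond C3–O and the ring bond C3–C4. C3 is then the carbene carbon of ethyl diazoacetate A3, the oxygen comes from scopoletin 5 and C4 is the formyl carbon of 2,4-diacetoxy-5-methoxybenzaldehyde A2.
- Forward key step: a dirhodium tetracarboxylate would turn A3 into a carbenoid, the phenol oxygen of 5 would add to it, and the oxonium ylide (or the metal enolate derived from it) would be intercepted by A2 in an aldol-type addition. This gives the open-chain hydroxy ester A1 without ring closure; lactonisation, dehydration and deacetylation would follow.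
- For it: it is the most convergent plan and the three components are small. The C3=C4 bond comes by loss of water and not by a dehydrogenation, and there is no migration selectivity to worry about. On step count it is equal or better.
- Against it: an ylide formed from a phenol collapses very quickly by 1,2-proton shift to the plain O–H insertion product. Interception needs an electrophile more reactive than A2, whose formyl group is deactivated by three oxygen donors and flanked by an ortho acetoxy group. The aldehyde can also take the carbenoid itself (carbonyl ylide, epoxide), the aryl acetates of A2 can be transferred to the phenol 5, and A2 has to be prepared.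
- Comparison: the chosen route gives up that convergence and accepts a redox adjustment, but each of its bonds is made in a separate step of an established type, and the uncertainty is confined to one regiochemical question.

Alternative 2: Only O1–C8a of the unprimed unit is cut. This leads back to the open cinnamic acid A5 (aryl and carboxyl trans across the double bond), which already carries the C3–O ether.
- Forward key step: a flavin photocatalyst under visible light and air would first isomerise the double bond by energy transfer so that the carboxyl group faces the arene, then oxidise the electron-rich ring by single-electron transfer. The carboxylate would attack the ring carbon para to the methoxy group, and rearomatisation would give the coumarin acetate A4, one deacetylation away from 10.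
- For it: the pyranone is formed directly at the coumarin oxidation level, so neither a dehydrogenation nor a migration is needed. The site of closure is well defined, since the other ortho carbon is flanked by the methoxy group. A5 should be reachable in very few steps by a Perkin-type condensation of an aryloxyacetic acid made from 5. On step economy and redox count this plan is stronger than the chosen one.
- Against it: A5 contains a second chromophore, the 7-alkoxycoumarin of the primed half, which absorbs in the near UV, can quench the excited flavin and can photodimerise at C3'=C4'. The double bond to be isomerised is an electron-rich alpha-aryloxy enoate that photosensitised oxygen can cleave. The alpha oxygen also changes the triplet energy and the oxidation potential on which the two roles of the flavin depend.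
- Comparison: the chosen route offers ground-state, thermally driven steps in which the primed coumarin is a spectator, at the price of about two more steps.

Alternative 3: The whole unprimed pyranone is taken apart. O1–C8a and C4–C4a are cut to the aryne A8, C4 is the formyl carbon of dimethylformamide A7, and C2–C3 with the ether oxygen comes from the silyl ketene acetal A9.
- Forward key step: fluoride would release A8 from an ortho-silylaryl triflate and the C=O bond of A7 would add across the aryne. The strained benzoxete would open to an ortho-quinone methide, A9 would add at C4, and the phenoxide would close the lactone with loss of the amine to give the bromocoumarin A6.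
- For it: one operation builds the ring and four bonds at the correct oxidation level. The regiochemistry of the aryne addition is predictable, because the oxygen nucleophile attacks the aryne carbon remote from bromine. It is as convergent as the chosen route and needs no redox step.
- Against it: the bromine of A8 is there only to steer that addition and must be removed afterwards by a reduction that spares the benzyl ether until wanted and does not touch C3'=C4'. The pentasubstituted aryne precursor is a multistep synthesis of its own. A9 has to be generated from an ester in the presence of the electrophilic coumarin of the primed half.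
- Comparison: overall it is longer than the chosen route, which starts from the indanone 1 with every ring substituent already in place.

Key step: step 4

Assumption: compounds 4, 6, 7 and 8 are handled as racemates; this is immaterial, because their one stereocentre becomes the sp2 carbon C3 in step 5.

## Route

Step 1
Reactants: 1 6-hydroxy-5-methoxyindan-1-one; 2 benzyl bromide
Product: 3 6-(benzyloxy)-5-methoxyindan-1-one
Conditions: K2CO3, DMF, rt
Reagents that add atoms: none
Why: Williamson ether synthesis: the phenoxide of 1 is benzylated on oxygen by SN2 on 2, the ketone alpha protons being far less acidic under carbonate. The benzyl ether masks the future C7 phenol against alkylation in step 3 and oxidation in steps 4 and 5.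

Step 2
Reactants: 3 6-(benzyloxy)-5-methoxyindan-1-one
Product: 4 rac-6-(benzyloxy)-2-bromo-5-methoxyindan-1-one
Conditions: CuBr2 (2.1 equiv), EtOAc/CHCl3, reflux
Reagents that add atoms: CuBr2 (copper dibromide), [Cu+2].[Br-].[Br-]
Why: Alpha-bromination of a ketone with CuBr2: bromine is delivered to the copper-bound enol, so the only enolisable position C2 should be monobrominated while the electron-rich ring, which free Br2 would attack, is left alone. The new stereocentre forms without control and 4 is racemic, which does not matter.

Step 3
Reactants: 4 rac-6-(benzyloxy)-2-bromo-5-methoxyindan-1-one; 5 scopoletin (7-hydroxy-6-methoxy-2H-chromen-2-one)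
Product: 6 rac-6-(benzyloxy)-5-methoxy-2-[(6-methoxy-2-oxo-2H-chromen-7-yl)oxy]indan-1-one
Conditions: K2CO3, dry DMF, rt to 40 °C
Reagents that add atoms: none
Why: SN2 displacement on an alpha-bromo ketone by a phenoxide (Williamson-type): the adjacent carbonyl accelerates substitution at C2, and the weakly basic phenoxide of 5 should favour substitution over elimination. Each enantiomer of 4 reacts with inversion, so 6 is racemic; the lactone of 5 is stable to dry carbonate.

Step 4
Reactants: 6 rac-6-(benzyloxy)-5-methoxy-2-[(6-methoxy-2-oxo-2H-chromen-7-yl)oxy]indan-1-one
Product: 8 rac-7-(benzyloxy)-6-methoxy-3-[(6-methoxy-2-oxo-2H-chromen-7-yl)oxy]chroman-2-one, via Criegee peroxyhemiketal 7 (not isolated)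
Conditions: mCPBA, TFA (cat.), CH2Cl2, 0 °C to rt
Reagents that add atoms: mCPBA (3-chloroperoxybenzoic acid), OOC(=O)c1cccc(Cl)c1
Why: Baeyer–Villiger oxidation of a 1-indanone to a 3,4-dihydrocoumarin, the closest known reaction type being the peracid ring expansion of 5-alkoxy-1-indanones. (1) The acid-activated ketone C1 of 6 adds the peracid to give the peroxyhemiketal 7; the alpha-aryloxy group makes this otherwise donor-deactivated aryl ketone more electrophilic. (2) In 7 the aryl carbon C7a shifts from C1 to the proximal peroxide oxygen as 3-chlorobenzoate leaves, so that O1–C8a is formed and the former C1–O bond becomes O1–C2; the six-membered lactone therefore arises by a 1,2-shift that enlarges the five-membered ring by one atom (a ring expansion, not an end-to-end cyclisation). (3) The selectivity needed is migration of C7a and not of C2: C7a is para to the methoxy group and migrates through a phenonium-like transition state as a p-anisyl group does, whereas C2 is a secondary carbon bearing an inductively withdrawing oxygen whose lone pairs are delocalised into the electron-poor coumarin and give a migrating carbon little help. (4) Both ring bonds of 7 can become antiperiplanar to the O–O bond, so the outcome is decided by these electronic factors. (5) The C3'=C4' enoate is too electron-poor to be epoxidised and the ethers are inert to the peracid. (6) No stereocentre is formed: C2 of 6 becomes C3 of 8 untouched and racemic, and it is removed in step 5.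

Step 5
Reactants: 8 rac-7-(benzyloxy)-6-methoxy-3-[(6-methoxy-2-oxo-2H-chromen-7-yl)oxy]chroman-2-one
Product: 9 7-(benzyloxy)-6-methoxy-3-[(6-methoxy-2-oxo-2H-chromen-7-yl)oxy]-2H-chromen-2-one
Conditions: DDQ, 1,4-dioxane, reflux
Reagents that add atoms: none
Why: Dehydrogenation of a 3,4-dihydrocoumarin with DDQ: hydride is abstracted from benzylic C4, whose cation is stabilised by the para benzyloxy group at C7, and loss of the acidic C3 proton gives the conjugated pyranone. The racemic stereocentre C3 disappears; the aryl benzyl ether and the second coumarin carry no comparably hydridic C–H bond.

Step 6
Reactants: 9 7-(benzyloxy)-6-methoxy-3-[(6-methoxy-2-oxo-2H-chromen-7-yl)oxy]-2H-chromen-2-one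
Product: 10 7-hydroxy-6-methoxy-3-[(6-methoxy-2-oxo-2H-chromen-7-yl)oxy]-2H-chromen-2-one
Conditions: BCl3, pentamethylbenzene, CH2Cl2, −78 °C to −40 °C; aq. work-up
Reagents that add atoms: none
Why: Lewis acid cleavage of an aryl benzyl ether with BCl3 and pentamethylbenzene as a non-basic cation scavenger: at low temperature the benzylic C–O bond ionises far more readily than a methyl C–O bond, so both methyl ethers, the C3–O–C7' ether and the two lactones should remain. The scavenger takes up the benzyl cation and prevents Friedel–Crafts benzylation of the electron-rich rings.

## Compound list

1 | 6-hydroxy-5-methoxyindan-1-one | COc1cc2c(cc1O)C(=O)CC2 | starting material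
2 | benzyl bromide | BrCc1ccccc1 | starting material
3 | 6-(benzyloxy)-5-methoxyindan-1-one | COc1cc2c(cc1OCc1ccccc1)C(=O)CC2 | intermediate
4 | rac-6-(benzyloxy)-2-bromo-5-methoxyindan-1-one (racemic, one enantiomer drawn) | COc1cc2c(cc1OCc1ccccc1)C(=O)[C@H](Br)C2 | intermediate
5 | scopoletin (7-hydroxy-6-methoxy-2H-chromen-2-one) | COc1cc2ccc(=O)oc2cc1O | starting material
6 | rac-6-(benzyloxy)-5-methoxy-2-[(6-methoxy-2-oxo-2H-chromen-7-yl)oxy]indan-1-one (racemic, one enantiomer drawn) | COc1cc2c(cc1OCc1ccccc1)C(=O)[C@@H](Oc1cc3oc(=O)ccc3cc1OC)C2 | intermediate
7 | Criegee peroxyhemiketal, 6-(benzyloxy)-1-hydroxy-5-methoxy-2-[(6-methoxy-2-oxo-2H-chromen-7-yl)oxy]indan-1-yl 3-chloroperoxybenzoate (racemic, both configurations at C1, not isolated) | COc1cc2c(cc1OCc1ccccc1)C(O)(OOC(=O)c1cccc(Cl)c1)[C@@H](Oc1cc3oc(=O)ccc3cc1OC)C2 | intermediate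
8 | rac-7-(benzyloxy)-6-methoxy-3-[(6-methoxy-2-oxo-2H-chromen-7-yl)oxy]chroman-2-one (racemic, one enantiomer drawn) | COc1cc2c(cc1OCc1ccccc1)OC(=O)[C@@H](Oc1cc3oc(=O)ccc3cc1OC)C2 | intermediate
9 | 7-(benzyloxy)-6-methoxy-3-[(6-methoxy-2-oxo-2H-chromen-7-yl)oxy]-2H-chromen-2-one | COc1cc2cc(Oc3cc4oc(=O)ccc4cc3OC)c(=O)oc2cc1OCc1ccccc1 | intermediate
10 | 7-hydroxy-6-methoxy-3-[(6-methoxy-2-oxo-2H-chromen-7-yl)oxy]-2H-chromen-2-one | COc1cc2cc(Oc3cc4oc(=O)ccc4cc3OC)c(=O)oc2cc1O | target

## Step count and least certain steps

Total step count: 6. Longest linear sequence: 6 steps (1 → 3 → 4 → 6 → 8 → 9 → 10); 2 and 5 are used as purchased.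

Step 4 (key step). What may go wrong: migration of the oxygen-bearing C2 in place of the aryl carbon, because an alpha oxygen can also assist a migrating carbon through its lone pair. The other risk is slow addition of the peracid to the donor-substituted aryl ketone, which leaves time for oxidation of the enol or of the arene. Fallback (sets out from 3, returns at 8): the ring expansion is done before the ether is in place. Oxidation of 3 with mCPBA should give 7-(benzyloxy)-6-methoxychroman-2-one F1, a case in which the aryl carbon competes only with an unsubstituted methylene group. Enolisation of F1 with LiN(SiMe3)2 at −78 °C and oxidation of the enolate with 2-(phenylsulfonyl)-3-phenyloxaziridine should give racemic 7-(benzyloxy)-3-hydroxy-6-methoxychroman-2-one F2. A Mitsunobu etherification of F2 with 5 (PPh3, diisopropyl azodicarboxylate, THF) should then deliver 8 with inversion at C3.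

Step 3. What may go wrong: base-induced loss of HBr from 4 to an indenone that polymerises, or self-condensation of the bromo ketone, in competition with substitution by the weakly nucleophilic phenoxide. Fallback (sets out from 3, returns at 6): the ether is formed by carbenoid O–H insertion instead of substitution. Claisen formylation of 3 (HCO2Et, NaH) should give 6-(benzyloxy)-2-(hydroxymethylidene)-5-methoxyindan-1-one F3. Deformylative diazo transfer (4-methylbenzenesulfonyl azide, Et3N) should give 6-(benzyloxy)-2-diazo-5-methoxyindan-1-one F4. Decomposition of F4 with catalytic Rh2(OAc)4 in the presence of 5 should insert the carbenoid into the phenolic O–H bond and give 6.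

Step 5. What may go wrong: slow hydride abstraction that demands long heating, with oxidation at the benzyl ether methylene and decomposition of the aryl lactone as side processes. Fallback (sets out from 8, returns at 9): selenoxide elimination. Deprotonation of 8 at C3 with LiN(SiMe3)2 at −78 °C and trapping with PhSeBr should give racemic 7-(benzyloxy)-6-methoxy-3-[(6-methoxy-2-oxo-2H-chromen-7-yl)oxy]-3-(phenylselanyl)chroman-2-one F5. H2O2 should oxidise it to the selenoxide 7-(benzyloxy)-6-methoxy-3-[(6-methoxy-2-oxo-2H-chromen-7-yl)oxy]-3-(phenylseleninyl)chroman-2-one F6, which should eliminate syn toward C4, the only carbon with beta hydrogens, to give 9.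

Step 6. What may go wrong: cleavage of a methyl ether alongside the benzyl ether once the neighbouring phenol is bound to boron, or Friedel–Crafts benzylation of an electron-rich ring if the scavenger is outrun. Fallback (sets out from 9, returns at 10): reductive instead of Lewis acidic cleavage, by catalytic transfer hydrogenolysis (Pd/C, zerovalent palladium on carbon, cyclohexa-1,4-diene, EtOAc/EtOH, rt). It is stopped as soon as 9 is consumed so that the C3'=C4' bond is not reduced; no new compound is made on this path (F0).

## Further compounds

F1 | step 4 | 7-(benzyloxy)-6-methoxychroman-2-one | COc1cc2c(cc1OCc1ccccc1)OC(=O)CC2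
F2 | step 4 | rac-7-(benzyloxy)-3-hydroxy-6-methoxychroman-2-one (racemic, one enantiomer drawn) | COc1cc2c(cc1OCc1ccccc1)OC(=O)[C@H](O)C2
F3 | step 3 | 6-(benzyloxy)-2-(hydroxymethylidene)-5-methoxyindan-1-one (double bond geometry immaterial) | COc1cc2c(cc1OCc1ccccc1)C(=O)C(=CO)C2
F4 | step 3 | 6-(benzyloxy)-2-diazo-5-methoxyindan-1-one | COc1cc2c(cc1OCc1ccccc1)C(=O)C(=[N+]=[N-])C2
F5 | step 5 | rac-7-(benzyloxy)-6-methoxy-3-[(6-methoxy-2-oxo-2H-chromen-7-yl)oxy]-3-(phenylselanyl)chroman-2-one (racemic) | COc1cc2c(cc1OCc1ccccc1)OC(=O)C(Oc1cc3oc(=O)ccc3cc1OC)([Se]c1ccccc1)C2
F6 | step 5 | 7-(benzyloxy)-6-methoxy-3-[(6-methoxy-2-oxo-2H-chromen-7-yl)oxy]-3-(phenylseleninyl)chroman-2-one (racemic, mixture of diastereomers) | COc1cc2c(cc1OCc1ccccc1)OC(=O)C(Oc1cc3oc(=O)ccc3cc1OC)([Se](=O)c1ccccc1)C2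
F0 | step 6 | none | none
A1 | alternative 1 | ethyl 3-(2,4-diacetoxy-5-methoxyphenyl)-3-hydroxy-2-[(6-methoxy-2-oxo-2H-chromen-7-yl)oxy]propanoate (racemic, one diastereomer drawn, configuration immaterial) | CCOC(=O)[C@@H](Oc1cc2oc(=O)ccc2cc1OC)[C@H](O)c1cc(OC)c(OC(C)=O)cc1OC(C)=O
A2 | alternative 1 | 2,4-diacetoxy-5-methoxybenzaldehyde | COc1cc(C=O)c(OC(C)=O)cc1OC(C)=O
A3 | alternative 1 | ethyl diazoacetate | CCOC(=O)C=[N+]=[N-]
A4 | alternative 2 | [6-methoxy-3-[(6-methoxy-2-oxochromen-7-yl)oxy]-2-oxochromen-7-yl] acetate | COc1cc2cc(Oc3cc4oc(=O)ccc4cc3OC)c(=O)oc2cc1OC(C)=O
A5 | alternative 2 | 3-(4-acetoxy-3-methoxyphenyl)-2-[(6-methoxy-2-oxo-2H-chromen-7-yl)oxy]prop-2-enoic acid, aryl and carboxyl trans across the double bond ((Z) by the sequence rules) | COc1cc(/C=C(\Oc2cc3oc(=O)ccc3cc2OC)C(O)=O)ccc1OC(C)=O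
A6 | alternative 3 | 7-(benzyloxy)-5-bromo-6-methoxy-3-[(6-methoxy-2-oxo-2H-chromen-7-yl)oxy]-2H-chromen-2-one | COc1c(Br)c2cc(Oc3cc4oc(=O)ccc4cc3OC)c(=O)oc2cc1OCc1ccccc1
A7 | alternative 3 | N,N-dimethylformamide | CN(C)C=O
A8 | alternative 3 | 5-(benzyloxy)-3-bromo-4-methoxy-1,2-didehydrobenzene (aryne) | COC1=C(Br)C#CC=C1OCc1ccccc1
A9 | alternative 3 | 6-methoxy-7-{[2-methoxy-2-(trimethylsilyloxy)ethenyl]oxy}-2H-chromen-2-one (double bond geometry immaterial) | COC(O[Si](C)(C)C)=COc1cc2oc(=O)ccc2cc1OC
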